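**Overview**
1. Numbering: C1 carries CH2OBz (C7), C2 the benzoate, C3 the free hydroxyl, C4=C5 is the alkene and C6 is the oxirane CH. The oxirane oxygen, O–C2 and O–C3 all stand on one face of the six-membered ring.
2. Retrosynthetic cuts, in order: C3–H (carbinol to enone, enone to dimethyl ketal), the benzoyl–O bond at C2, both oxirane bonds O–C1 and O–C6, C2–H (carbinol to dienone), one MeO–C3 bond (ketal to arene), the C7–O ester bond and C7–H, which ends at o-vanillin.
3. Forward: the carbocycle is never built. It is the benzene ring of o-vanillin, dearomatised with iodine(III) in methanol. The oxirane is the only ring that is closed (step 5).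
4. Enabling feature: O–C2 sits on the ring carbon next to oxirane carbon C1 and on the same face as the oxirane oxygen. At the cyclohexa-1,3-diene stage a free C2 hydroxyl is therefore allylic to C1=C6 and can pass an oxygen atom to that alkene from its own face.
5. Stereochemistry: C2 comes from a catalytic CBS reduction of the dienone. C1 and C6 are relayed from C2 in the directed epoxidation. C3 comes from hydride attack on the enone opposite the C2 benzoate and the oxirane.

Key step: step 5

Assumption: in the CBS complex the fully substituted ketal carbon C3 is taken as the larger flank of the C2 carbonyl and the sp2 carbon C1 as the smaller. The sense of induction is to be established by a Mosher ester check on the first batch.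

Step 1
Reactants: 1 o-vanillin (2-hydroxy-3-methoxybenzaldehyde)
Product: 2 o-vanillyl alcohol (2-(hydroxymethyl)-6-methoxyphenol)
Conditions: NaBH4, MeOH, 0 °C; aq NH4Cl
Reagents that add atoms: none
Why: Borohydride reduction of an aryl aldehyde is fast and chemoselective, the phenol and the aryl methyl ether are inert to it, and no stereocentre arises.

Step 2
Reactants: 2 o-vanillyl alcohol; 3 benzoic acid
Product: 4 2-hydroxy-3-methoxybenzyl benzoate
Conditions: BzOH (1.3 equiv), PPh3, DIAD, THF, 0 °C to rt
Reagents that add atoms: benzoic acid (3), O=C(O)c1ccccc1
Why: Mitsunobu esterification is known to acylate phenolic benzyl alcohols at the alcohol only, because the oxyphosphonium ion forms at the aliphatic hydroxyl and only the far more acidic carboxylic acid acts as pronucleophile, and the slightly acidic medium never produces the phenoxide that would expel the ortho benzoate as an o-quinone methide (the weakness of any base- or amine-mediated cleavage of a bis-benzoate).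

Step 3
Reactants: 4 2-hydroxy-3-methoxybenzyl benzoate
Product: 5 o-quinone monoketal, (5,5-dimethoxy-6-oxocyclohexa-1,3-dien-1-yl)methyl benzoate (C2 ketone, C3 dimethyl ketal, C1=C6–C5=C4 diene)
Conditions: PhI(OAc)2 (1.05 equiv), MeOH–CH2Cl2 (1:4), −10 °C; cold aq NaHCO3 wash, Na2SO4 then 4 Å MS; kept as a dilute solution below −20 °C and used at once
Reagents that add atoms: methanol, CO
Why: Hypervalent iodine oxidative dearomatisation of a 2-methoxyphenol, in which the phenol exchanges onto iodine(III) and methanol then attacks the ortho carbon that already bears methoxy, where the developing positive charge is best stabilised, while cold and dilution hold back the Diels–Alder self-dimerisation of the dienone.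

Step 4
Reactants: 5 o-quinone monoketal
Product: 6 (S)-dienol, [(6S)-6-hydroxy-5,5-dimethoxycyclohexa-1,3-dien-1-yl]methyl benzoate (the carbinol is C2 of the overview numbering)
Conditions: Me-CBS (20 mol %, as the single enantiomer that furnishes the S carbinol), catecholborane (2 equiv), toluene–CH2Cl2, −78 °C; cold aq NaHCO3; crude product kept cold with a trace of Et3N
Reagents that add atoms: none
Why: Corey–Bakshi–Shibata reduction, established for 2-substituted cyclohex-2-enones and for α-keto acetals, in which the carbonyl oxygen binds the ring boron through the lone pair next to the smaller flank and the nitrogen-bound borane passes hydride to one face through a six-membered transition state, which sets C2 as S, and catecholborane at −78 °C reduces 1,2 without touching diene, ketal or ester.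

Step 5
Reactants: 6 (S)-dienol
Product: 7 syn epoxy alcohol, [(1R,2S,6S)-2-hydroxy-3,3-dimethoxy-7-oxabicyclo[4.1.0]hept-4-en-1-yl]methyl benzoate (oxirane oxygen cis to the C2 hydroxyl)
Conditions: VO(acac)2 (3 mol %), t-BuOOH (5.5 M in decane, 1.3 equiv), 2,6-lutidine (0.2 equiv), CH2Cl2, −10 to 0 °C; aq Na2S2O3; Et3N-deactivated silica
Reagents that add atoms: tert-butyl hydroperoxide, CC(C)(C)OO
Why: The C2 hydroxyl exchanges onto vanadium(V) as an alkoxide beside the coordinated tert-butyl peroxide, and the activated peroxide oxygen is handed in one concerted event to the adjacent C1=C6 π bond with release of tert-butanol. The closest known reaction type is the vanadium/alkyl hydroperoxide epoxidation of cyclic allylic alcohols and dienols, which is reliably syn selective. The oxirane closes by direct oxygen-atom transfer, a suprafacial [2+1] addition that forms O–C1 and O–C6 together, and not by a displacement. Both new stereocentres, the fully substituted C1 and C6, are controlled by the C2 carbinol, because a metal tethered to the C2 oxygen (held pseudoaxial by A(1,2) strain with CH2OBz) can reach only the face on which that oxygen stands. The step needs site selectivity for C1=C6 over C4=C5, secured because the hydroxyl is allylic to the trisubstituted C1=C6 but only homoallylic, across the ketal carbon, to C4=C5. The buffered, nearly neutral medium keeps the dienol from ionising its ketal, losing methanol and falling back to the arene.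

Step 6
Reactants: 7 syn epoxy alcohol; 8 benzoyl chloride
Product: 9 epoxy ketal dibenzoate, [(1S,2S,6S)-2-benzoyloxy-3,3-dimethoxy-7-oxabicyclo[4.1.0]hept-4-en-1-yl]methyl benzoate (same spatial arrangement as 7; the C1 descriptor changes by CIP priority only)
Conditions: BzCl (1.5 equiv), pyridine (4 equiv), DMAP (10 mol %), CH2Cl2, 0 °C to rt
Reagents that add atoms: benzoyl chloride (8), O=C(Cl)c1ccccc1
Why: DMAP-catalysed acylation through the N-benzoylpyridinium ion reaches even this carbinol flanked by two fully substituted carbons, the C2–O bond is not broken so the configuration is kept, and the mildly basic medium is harmless to ketal and oxirane.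

Step 7
Reactants: 9 epoxy ketal dibenzoate
Product: 10 epoxy enone, [(1S,2S,6S)-2-benzoyloxy-3-oxo-7-oxabicyclo[4.1.0]hept-4-en-1-yl]methyl benzoate
Conditions: silica gel wetted with 10% aq oxalic acid, CH2Cl2, 0 °C; filtration, no base, concentrated cold and used directly
Reagents that add atoms: water, O
Why: Acid-catalysed ketal hydrolysis on wet silica gel, in which the allylic dimethyl ketal ionises to a conjugated oxocarbenium ion much more readily than the oxirane (whose carbons are deactivated by the neighbouring acyloxy groups) opens, as known for epoxides of quinone monoketals, and the exclusion of base prevents enolisation at C2, which would scramble that centre and open the oxirane by β-elimination.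

Step 8
Reactants: 10 epoxy enone
Product: 11 target CNP0285759.1, [(1S,2R,3R,6S)-2-benzoyloxy-3-hydroxy-7-oxabicyclo[4.1.0]hept-4-en-1-yl]methyl benzoate
Conditions: NaBH4 (1 equiv), CeCl3·7H2O (1.1 equiv), MeOH–CH2Cl2 (3:1), −78 °C; pH 7 phosphate buffer
Reagents that add atoms: none
Why: Luche reduction gives clean 1,2-addition to the enone, and hydride should enter anti to the adjacent C2–OBz bond (polar Felkin–Anh model) on the face opposite the benzoate and the oxirane oxygen, so the new hydroxyl ends cis to O–C2 (3R), while the cold neutral work-up avoids benzoyl migration from O–C2 to O–C3.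

**Compound list**
1 | o-vanillin (2-hydroxy-3-methoxybenzaldehyde) | COc1cccc(C=O)c1O | starting material
2 | o-vanillyl alcohol | COc1cccc(CO)c1O | intermediate
3 | benzoic acid | O=C(O)c1ccccc1 | starting material
4 | 2-hydroxy-3-methoxybenzyl benzoate | COc1cccc(COC(=O)c2ccccc2)c1O | intermediate
5 | (5,5-dimethoxy-6-oxocyclohexa-1,3-dien-1-yl)methyl benzoate | COC1(OC)C=CC=C(COC(=O)c2ccccc2)C1=O | intermediate
6 | [(6S)-6-hydroxy-5,5-dimethoxycyclohexa-1,3-dien-1-yl]methyl benzoate | O=C(OCC1=CC=CC(OC)(OC)[C@H]1O)c1ccccc1 | intermediate
7 | [(1R,2S,6S)-2-hydroxy-3,3-dimethoxy-7-oxabicyclo[4.1.0]hept-4-en-1-yl]methyl benzoate | O=C(OC[C@]12O[C@H]1C=CC(OC)(OC)[C@H]2O)c1ccccc1 | intermediate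
8 | benzoyl chloride | O=C(Cl)c1ccccc1 | starting material
9 | [(1S,2S,6S)-2-benzoyloxy-3,3-dimethoxy-7-oxabicyclo[4.1.0]hept-4-en-1-yl]methyl benzoate | O=C(OC[C@]12O[C@H]1C=CC(OC)(OC)[C@H]2OC(=O)c1ccccc1)c1ccccc1 | intermediate
10 | [(1S,2S,6S)-2-benzoyloxy-3-oxo-7-oxabicyclo[4.1.0]hept-4-en-1-yl]methyl benzoate | O=C(OC[C@]12O[C@H]1C=CC(=O)[C@H]2OC(=O)c1ccccc1)c1ccccc1 | intermediate
11 | [(1S,2R,3R,6S)-2-benzoyloxy-3-hydroxy-7-oxabicyclo[4.1.0]hept-4-en-1-yl]methyl benzoate | O=C(OC[C@]12O[C@H]1C=C[C@@H](O)[C@H]2OC(=O)c1ccccc1)c1ccccc1 | target

Total step count: 8. Longest linear sequence: 8 steps (1 to 11).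

**Steps most likely to fail**

Step 4 (reduction of the short-lived dienone). The dienone may dimerise by Diels–Alder reaction while methanol and water are being removed. The catalyst may also distinguish the two bulky flanks of the carbonyl only poorly, so that enantiomeric purity stays low. The fallback moves absolute control from catalysis to a resolution. It sets out from 4. The iodine(III) oxidation is run in neat methanol at −20 °C, and CeCl3·7H2O and NaBH4 are added to the same flask at −78 °C, so that 5 is reduced as soon as it forms and is never concentrated. This gives the racemic dienol F1. The conditions of steps 5 and 6 turn it into the racemic syn epoxy alcohol F2 and then the racemic epoxy ketal dibenzoate F3, the sturdiest compound of the series. F3 is separated by preparative chromatography on a polysaccharide chiral stationary phase. The (1S,2S,6S) enantiomer is 9, where the route is rejoined.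

Step 5 (directed epoxidation of the acid-labile dienol). Vanadium acting as a Lewis acid may ionise the ketal, so that the dienol loses methanol and re-aromatises, or vanadium(V) may oxidise the carbinol back to the dienone. The fallback gives up the metal. Delivery through a covalent metal alkoxide is replaced by delivery through a hydrogen bond (Henbest effect). Compound 6 is treated with purified mCPBA in a two-phase CH2Cl2/aq NaHCO3 system at 0 °C, where the C2 hydroxyl binds the peracid and guides it to the near alkene on its own face. No Lewis acid and no alcohol-oxidising species is present. The fallback sets out from 6 and comes back at 7, and it passes through no compound that is not already listed (none F0).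

Step 8 (last stereocentre). Facial selectivity may be poor, because the CH2OBz group on C1 shields the upper face and may offset the bias exerted by the C2 benzoate, so that hydride also enters from the lower face. The fallback accepts the wrong face and corrects it by inversion. It sets out from 10, whose reduction is taken as it falls, and the C3 epimer with trans C2/C3 oxygens F4 is isolated. Its allylic carbinol is inverted by a Mitsunobu reaction with chloroacetic acid (PPh3, DIAD, toluene, 0 °C) to the cis chloroacetate F5. Thiourea (EtOH–THF, mild warming, NaHCO3 wash) then removes the chloroacetyl group selectively beside the two benzoates and returns the route at 11.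

**Further compounds**
F1 | step 4 | racemic [6-hydroxy-5,5-dimethoxycyclohexa-1,3-dien-1-yl]methyl benzoate (both enantiomers) | O=C(OCC1=CC=CC(OC)(OC)[C@H]1O)c1ccccc1.O=C(OCC1=CC=CC(OC)(OC)[C@@H]1O)c1ccccc1
F2 | step 4 | racemic syn epoxy alcohol, (1R*,2S*,6S*)-2-hydroxy-3,3-dimethoxy-7-oxabicyclo[4.1.0]hept-4-en-1-yl]methyl benzoate (both enantiomers) | O=C(OC[C@]12O[C@H]1C=CC(OC)(OC)[C@H]2O)c1ccccc1.O=C(OC[C@@]12O[C@@H]1C=CC(OC)(OC)[C@@H]2O)c1ccccc1
F3 | step 4 | racemic epoxy ketal dibenzoate, (1S*,2S*,6S*) (both enantiomers) | O=C(OC[C@]12O[C@H]1C=CC(OC)(OC)[C@H]2OC(=O)c1ccccc1)c1ccccc1.O=C(OC[C@@]12O[C@@H]1C=CC(OC)(OC)[C@@H]2OC(=O)c1ccccc1)c1ccccc1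
F0 | step 5 | none | none
F4 | step 8 | C3 epimer, [(1S,2R,3S,6S)-2-benzoyloxy-3-hydroxy-7-oxabicyclo[4.1.0]hept-4-en-1-yl]methyl benzoate | O=C(OC[C@]12O[C@H]1C=C[C@H](O)[C@H]2OC(=O)c1ccccc1)c1ccccc1
F5 | step 8 | cis chloroacetate, [(1S,2R,3R,6S)-2-benzoyloxy-3-(2-chloroacetoxy)-7-oxabicyclo[4.1.0]hept-4-en-1-yl]methyl benzoate | O=C(OC[C@]12O[C@H]1C=C[C@@H](OC(=O)CCl)[C@H]2OC(=O)c1ccccc1)c1ccccc1
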